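The reagent cannot go wholly into the substrate in this flask, because in the reaction phase it decomposes at 0.018 min⁻¹ while even the full charge of substrate takes it at 0.00860 min⁻¹.

substrate 2.0 M; reagent in the second phase 3.60 M; protic impurity 0.400 M; time 25 h; volume of the second phase over the first 2.0

- the target standing at 25 h, as a percentage of the substrate charged
- the change that raises the amount of target at 25 h, in percent of the substrate charged most ("none" if none brings more than 2 percentage points) (alder / oak / none)
- amount of target at 25 h, in percent of the substrate charged, after oak

- in the second phase: reagent in the second phase; everything else is in the first
- charges count per volume of the first phase; a concentration in a rate is the amount of a species over the volume of its own phase; every rate counts per litre of the first phase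
- run time (flask): 25 h

    reagent in the reaction phase ⇌ reagent in the second phase, rate k1*([reagent in the reaction phase] - [reagent in the second phase]/K1) per volume of the first phase (K1 = 0.49, k1 = 0.15 min⁻¹)
    substrate + reagent in the reaction phase → target (k2 = 0.0043 M⁻¹ min⁻¹)
    reagent in the reaction phase + target → over-reacted product (k3 = 4.6 × 10⁻⁴ M⁻¹ min⁻¹)
    reagent in the reaction phase + protic impurity → quenched reagent (k4 = 0.049 M⁻¹ min⁻¹)
    reagent in the reaction phase → decomposed reagent (k5 = 0.018 min⁻¹)

Build the flask up by hand. With the main step alone, you have 3.60 M of reagent against 2.0 M of substrate, so the reckoning gives 100% target.

Add decomposition, and the number to carry appears: the crossing concentration, the substrate concentration at which the main step and decomposition take reagent equally, 4.19 M. The share reaching substrate is [substrate]/([substrate] + crossing concentration), a saturation curve with the crossing in the place of a Michaelis constant. Summed over the run, reagent spent equals substrate consumed plus the crossing concentration times the logarithm of charged over remaining substrate. Spending 3.60 M this way leaves 1.06 M of substrate, so target falls to 47.0%.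

Add the protic impurity, which leaves 3.20 M to spend, and substrate stops near 1.14 M; the balance holds because nearly all of the impurity is consumed by then. Add over-reaction, with selectivity factor 9.35, and my target is 41.4%.

Transfer is quicker than decomposition, and the reagent's lifetime against decomposition across both phases, 110 min, is far shorter than the run. The balance holds no transfer coefficient, so I expect oak to leave 41.4%. Alder takes substrate to about 0.546 M, so I choose alder.

The forecast gives 41.2%, slightly below my figure, names alder, and gives 41.2% after oak, reasoning that “Oak only speeds up a process that already finishes”.

The simulation gives 41.2%, with alder best at 25 percentage points against 0 points for oak, and 41.2% after oak.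

In this flask, half of the target-making turnover was done by 0.825 h, and at 2.50 h, with substrate at 63.4% and 7.73% of the reagent left in the second phase, the crossing gave the main step a share, against decomposition, of 23.2%. By 12.5 h the reaction phase held 2.85 × 10⁻⁴ M of reagent, with target at 41.2% and decomposed reagent at 2.32 M. A neighbouring flask, with 1.0 M of protic impurity, ended at 35.1% target and 64.0% substrate, where the crossing balance gives 2.59 M spent against 2.61 M left after quenching.

(The numbers were set for the occasion; the rest is arithmetic.)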